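**Plan**

- Retrosynthesis: the three MOM ethers come off last, and the C2 stereocentre is traced back to the C2=C3 bond of a flavone. Ring C of that flavone is cut at C4a–C4, C3–C4 and O1–C2, giving a ring-A aryl iodide, carbon monoxide (as C4) and a ring-B terminal alkyne that already carries the fused dimethylpyran.
- Enabling feature: C4 sits between C4a and C3, and ring A is a 2,4-diprenylphloroglucinol. Its two oxygens ortho to C4a (the future O1 and O5) are related by a mirror plane through C4a and C7, so CO can be inserted at the C–I carbon and either oxygen closes ring C to the same flavone.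
- Forward order: ring A is dressed by three directed metalations (prenyl, prenyl, iodine) and carried as its triacetate. The dimethylpyran is built on resorcinol and the alkyne attached. Ring C is then closed in one carbonylative operation, and the C2=C3 bond is reduced last.
- Stereochemistry: the single stereocentre (2S) comes from ligand-controlled hydride delivery to C2 by a chiral copper hydride; only a mild acetal cleavage follows it.

Key step: step 11

Assumption: (S)-DTBM-SEGPHOS is taken to be the ligand antipode that delivers hydride to the C2 face giving 2S; a small-scale trial settles the sense of induction, and the (R) ligand is used if it is reversed.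

**Route**

Step 1
Reactants: 1 phloroglucinol
Product: 2 1,3,5-tris(methoxymethoxy)benzene
Conditions: NaH (3.6 equiv), MOMCl (3.6 equiv), DMF, 0 °C → rt
Reagents that add atoms: chloromethyl methyl ether (MOMCl), COCCl
Why: Williamson-type O-alkylation of the phenoxides with a hard α-chloro ether installs three acetals that protect the oxygens and act as ortho-directing groups for the metalations that follow.

Step 2
Reactants: 2 1,3,5-tris(methoxymethoxy)benzene; 3 prenyl bromide
Product: 5 1,3,5-tris(methoxymethoxy)-2-(3-methylbut-2-enyl)benzene, via aryllithium 4 (not isolated)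
Conditions: n-BuLi (1.1 equiv), TMEDA, THF, −20 → 0 °C; CuBr·SMe2 (10 mol %), prenyl bromide (1.2 equiv), −78 °C → rt
Reagents that add atoms: prenyl bromide (3), CC(C)=CCBr
Why: Directed ortho-metalation at a ring CH flanked by two OMOM groups, followed by copper-catalysed SN2 allylation, should deliver the linear prenyl group on carbon only.

Step 3
Reactants: 5 1,3,5-tris(methoxymethoxy)-2-(3-methylbut-2-enyl)benzene; 3 prenyl bromide
Product: 7 1,3,5-tris(methoxymethoxy)-2,4-bis(3-methylbut-2-enyl)benzene, via aryllithium 6 (not isolated)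
Conditions: n-BuLi (1.1 equiv), TMEDA, THF, −20 → 0 °C; CuBr·SMe2 (10 mol %), prenyl bromide (1.2 equiv), −78 °C → rt
Reagents that add atoms: prenyl bromide (3), CC(C)=CCBr
Why: A second directed ortho-metalation at one of the two equivalent remaining ring positions (each between two OMOM groups) should be kinetically faster than deprotonation of the benzylic-allylic CH2, and the allylation repeats step 2.

Step 4
Reactants: 7 1,3,5-tris(methoxymethoxy)-2,4-bis(3-methylbut-2-enyl)benzene
Product: 9 2-iodo-1,3,5-tris(methoxymethoxy)-4,6-bis(3-methylbut-2-enyl)benzene, via aryllithium 8 (not isolated)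
Conditions: n-BuLi (1.15 equiv), TMEDA, THF, −20 → 0 °C; I2 (1.2 equiv), THF, −78 °C; aq. Na2S2O3
Reagents that add atoms: iodine, II
Why: Directed ortho-metalation of the last ring CH and iodinolysis of the aryllithium at low temperature place iodine regiospecifically and avoid electrophilic iodination conditions, under which a free ortho-prenylphenol would be at risk of iodoetherification.

Step 5
Reactants: 9 2-iodo-1,3,5-tris(methoxymethoxy)-4,6-bis(3-methylbut-2-enyl)benzene
Product: 11 2-iodo-4,6-bis(3-methylbut-2-enyl)benzene-1,3,5-triyl triacetate, via iodotriol 10 (not isolated)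
Conditions: HCl (2 M in MeOH), 0 °C → rt; concentrate below 30 °C; Ac2O, pyridine, DMAP (cat.), CH2Cl2, 0 °C → rt
Reagents that add atoms: acetic anhydride, CC(=O)OC(C)=O
Why: Acid-catalysed acetal exchange with methanol frees the three di-ortho-substituted (hence readily cleaved) MOM ethers under mild conditions, and immediate peracetylation of the crude, air-sensitive iodotriol should give a stable aryl iodide of the iodophenol acetate type used in carbonylative annulations.

Step 6
Reactants: 12 resorcinol; 13 3-methylbut-2-enoic acid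
Product: 15 7-hydroxy-2,2-dimethylchroman-4-one, via aryl enone 14 (not isolated)
Conditions: Eaton's reagent (P2O5/MeSO3H), 70 °C
Reagents that add atoms: 3-methylbut-2-enoic acid (13), CC(C)=CC(=O)O
Why: Friedel–Crafts acylation at C4 of resorcinol followed by intramolecular oxa-Michael addition of the ortho-hydroxyl is the classical, regiochemically unambiguous entry to the linear 7-oxygenated 2,2-dimethylchroman skeleton.

Step 7
Reactants: 15 7-hydroxy-2,2-dimethylchroman-4-one
Product: 17 2,2-dimethyl-2H-chromen-7-ol, via chromanediol 16 (not isolated)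
Conditions: LiAlH4 (2 equiv), THF, 0 °C → reflux; Rochelle salt work-up; TsOH·H2O (2 mol %), toluene, 50 °C
Reagents that add atoms: none
Why: Hydride reduction of the ketone, then acid-catalysed E1 dehydration of the benzylic carbinol (cation stabilised by the ortho ring oxygen and the para hydroxyl), should give the conjugated chromene as in the established precocene-type sequence.

Step 8
Reactants: 17 2,2-dimethyl-2H-chromen-7-ol
Product: 19 7-hydroxy-2,2-dimethyl-2H-chromene-6-carbaldehyde, via salicyl alcohol 18 (not isolated)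
Conditions: MgCl2 (2 equiv), Et3N (4 equiv), (CH2O)n (6 equiv), MeCN, reflux
Reagents that add atoms: paraformaldehyde (as formaldehyde), C=O
Why: In the Casnati–Skattebøl ortho-formylation the magnesium phenoxide delivers formaldehyde only ortho to the hydroxyl, and as with other 3-alkoxyphenols the unhindered C6 (para to the ring oxygen) is expected to be preferred over C8, which is flanked by two oxygens.

Step 9
Reactants: 19 7-hydroxy-2,2-dimethyl-2H-chromene-6-carbaldehyde
Product: 20 7-(methoxymethoxy)-2,2-dimethyl-2H-chromene-6-carbaldehyde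
Conditions: NaH (1.3 equiv), MOMCl (1.3 equiv), DMF, 0 °C → rt
Reagents that add atoms: chloromethyl methyl ether (MOMCl), COCCl
Why: O-alkylation of the sodium phenoxide of a chelated salicylaldehyde gives an acetal that is stable to the carbonate, amine and hydride conditions still to come.

Step 10
Reactants: 20 7-(methoxymethoxy)-2,2-dimethyl-2H-chromene-6-carbaldehyde
Product: 21 6-ethynyl-7-(methoxymethoxy)-2,2-dimethyl-2H-chromene
Conditions: dimethyl (1-diazo-2-oxopropyl)phosphonate (1.3 equiv), K2CO3 (2 equiv), MeOH, 0 °C → rt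
Reagents that add atoms: dimethyl (1-diazo-2-oxopropyl)phosphonate (Ohira–Bestmann reagent), CC(=O)C(=[N+]=[N-])P(=O)(OC)OC
Why: Seyferth–Gilbert homologation in the Ohira–Bestmann variant converts non-enolisable aryl aldehydes into terminal alkynes under mild carbonate conditions that leave the MOM ether and the chromene untouched.

Step 11
Reactants: 11 2-iodo-4,6-bis(3-methylbut-2-enyl)benzene-1,3,5-triyl triacetate; 21 6-ethynyl-7-(methoxymethoxy)-2,2-dimethyl-2H-chromene; 22 carbon monoxide
Product: 25 5,7-dihydroxy-2-[7-(methoxymethoxy)-2,2-dimethyl-2H-chromen-6-yl]-6,8-bis(3-methylbut-2-enyl)-4H-chromen-4-one, via ynone triacetate 23 (not isolated), via enaminone 24 (not isolated)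
Conditions: PdCl2(PPh3)2 (5 mol %), thiourea (5 mol %), dppp (5 mol %), DBU (2 equiv), Et2NH (solvent), CO (1 atm), 40 °C, then 60 °C
Reagents that add atoms: carbon monoxide (22), [C-]#[O+]
Why: Oxidative addition of Pd(0) into the C–I bond, CO insertion to the aroyl–palladium species, copper-free alkynyl transfer and reductive elimination should give ynone 23 (forming C4a–C4 and C3–C4), after which diethylamine adds to the ynone and, assisted by DBU, removes the acetyl groups to give enaminone 24. The freed ortho-phenol then closes ring C by 6-endo-trig addition–elimination at the amine-bearing carbon (formally 6-endo-dig on the ynone), forming O1–C2 and expelling diethylamine. The closest known reaction type is the palladium–thiourea–dppp-catalysed carbonylative annulation of ortho-iodophenol acetates with terminal alkynes to flavones. No stereocentre is formed. The step needs carbonylative over direct coupling and 6-endo over 5-exo closure: the aryl–palladium centre flanked by two ortho acetoxy groups should insert CO readily and couple slowly without it, the acetates keep the phenol masked until the ketone is in place (no benzofuran), and closure through the enaminone leaves only the six-membered mode (no aurone). Because the two acetoxy groups flanking the C–I carbon are mirror-related, either one becomes O1 and a single flavone should result.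

Step 12
Reactants: 25 5,7-dihydroxy-2-[7-(methoxymethoxy)-2,2-dimethyl-2H-chromen-6-yl]-6,8-bis(3-methylbut-2-enyl)-4H-chromen-4-one
Product: 26 5,7-bis(methoxymethoxy)-2-[7-(methoxymethoxy)-2,2-dimethyl-2H-chromen-6-yl]-6,8-bis(3-methylbut-2-enyl)-4H-chromen-4-one
Conditions: NaH (3 equiv), MOMCl (3 equiv), DMF, 0 °C → rt
Reagents that add atoms: chloromethyl methyl ether (MOMCl), COCCl
Why: Full deprotonation breaks the 5-OH···O=C4 chelate, and the small, hard electrophile should alkylate both the peri phenoxide and the 7-phenoxide between the two prenyl groups on oxygen, removing all acidic protons before the hydride step.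

Step 13
Reactants: 26 5,7-bis(methoxymethoxy)-2-[7-(methoxymethoxy)-2,2-dimethyl-2H-chromen-6-yl]-6,8-bis(3-methylbut-2-enyl)-4H-chromen-4-one
Product: 28 (2S)-5,7-bis(methoxymethoxy)-2-[7-(methoxymethoxy)-2,2-dimethyl-2H-chromen-6-yl]-6,8-bis(3-methylbut-2-enyl)chroman-4-one, via silyl enol ether 27 (not isolated)
Conditions: Cu(OAc)2 (5 mol %), (S)-DTBM-SEGPHOS (5.5 mol %), (EtO)2MeSiH (3 equiv), toluene, 0 °C → rt; then AcOH/NaOAc buffer (pH 4–5), THF/H2O, 0 °C
Reagents that add atoms: none
Why: Ligand-controlled asymmetric copper hydride 1,4-reduction of the chromone enone, a reaction type established for 2-substituted chromones, delivers hydride to one face of C2 within the chiral bisphosphine pocket and so sets 2S, while the absence of a protic additive keeps the product as silyl enol ether 27 until work-up (no 1,2-over-reduction, no enolate ring opening) and leaves the prenyl and chromene alkenes unreduced.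

Step 14
Reactants: 28 (2S)-5,7-bis(methoxymethoxy)-2-[7-(methoxymethoxy)-2,2-dimethyl-2H-chromen-6-yl]-6,8-bis(3-methylbut-2-enyl)chroman-4-one
Product: 29 euchrenone a3
Conditions: HCl (2 M in MeOH)/THF 3:1, rt → 35 °C, monitored and stopped at full conversion
Reagents that add atoms: none
Why: Acid-catalysed acetal exchange with methanol removes the three aryl MOM ethers (the peri 5-O and the di-ortho-substituted 7-O acetals being especially labile) under conditions routinely used for prenylated and pyrano-fused flavonoids, and the non-basic medium avoids the retro-oxa-Michael ring opening that would racemise C2.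

**Compound list**

1 | phloroglucinol (benzene-1,3,5-triol) | Oc1cc(O)cc(O)c1 | starting material
2 | 1,3,5-tris(methoxymethoxy)benzene | COCOc1cc(OCOC)cc(OCOC)c1 | intermediate
3 | prenyl bromide (1-bromo-3-methylbut-2-ene) | CC(C)=CCBr | starting material
4 | [2,4,6-tris(methoxymethoxy)phenyl]lithium | [Li]c1c(OCOC)cc(OCOC)cc1OCOC | intermediate (not isolated)
5 | 1,3,5-tris(methoxymethoxy)-2-(3-methylbut-2-enyl)benzene | CC(C)=CCc1c(OCOC)cc(OCOC)cc1OCOC | intermediate
6 | [2,4,6-tris(methoxymethoxy)-3-(3-methylbut-2-enyl)phenyl]lithium | [Li]c1c(OCOC)cc(OCOC)c(CC=C(C)C)c1OCOC | intermediate (not isolated)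
7 | 1,3,5-tris(methoxymethoxy)-2,4-bis(3-methylbut-2-enyl)benzene | CC(C)=CCc1c(OCOC)cc(OCOC)c(CC=C(C)C)c1OCOC | intermediate
8 | [2,4,6-tris(methoxymethoxy)-3,5-bis(3-methylbut-2-enyl)phenyl]lithium | [Li]c1c(OCOC)c(CC=C(C)C)c(OCOC)c(CC=C(C)C)c1OCOC | intermediate (not isolated)
9 | 2-iodo-1,3,5-tris(methoxymethoxy)-4,6-bis(3-methylbut-2-enyl)benzene | Ic1c(OCOC)c(CC=C(C)C)c(OCOC)c(CC=C(C)C)c1OCOC | intermediate
10 | 2-iodo-4,6-bis(3-methylbut-2-enyl)benzene-1,3,5-triol | Oc1c(I)c(O)c(CC=C(C)C)c(O)c1CC=C(C)C | intermediate (not isolated)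
11 | 2-iodo-4,6-bis(3-methylbut-2-enyl)benzene-1,3,5-triyl triacetate | CC(=O)Oc1c(I)c(OC(C)=O)c(CC=C(C)C)c(OC(C)=O)c1CC=C(C)C | intermediate
12 | resorcinol (benzene-1,3-diol) | Oc1cccc(O)c1 | starting material
13 | 3-methylbut-2-enoic acid | CC(C)=CC(=O)O | starting material
14 | 1-(2,4-dihydroxyphenyl)-3-methylbut-2-en-1-one | CC(C)=CC(=O)c1ccc(O)cc1O | intermediate (not isolated)
15 | 7-hydroxy-2,2-dimethylchroman-4-one | CC1(C)CC(=O)c2ccc(O)cc2O1 | intermediate
16 | (±)-2,2-dimethylchromane-4,7-diol | CC1(C)CC(O)c2ccc(O)cc2O1 | intermediate (not isolated)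
17 | 2,2-dimethyl-2H-chromen-7-ol | CC1(C)C=Cc2ccc(O)cc2O1 | intermediate
18 | 6-(hydroxymethyl)-2,2-dimethyl-2H-chromen-7-ol | CC1(C)C=Cc2cc(CO)c(O)cc2O1 | intermediate (not isolated)
19 | 7-hydroxy-2,2-dimethyl-2H-chromene-6-carbaldehyde | CC1(C)C=Cc2cc(C=O)c(O)cc2O1 | intermediate
20 | 7-(methoxymethoxy)-2,2-dimethyl-2H-chromene-6-carbaldehyde | COCOc1cc2OC(C)(C)C=Cc2cc1C=O | intermediate
21 | 6-ethynyl-7-(methoxymethoxy)-2,2-dimethyl-2H-chromene | C#Cc1cc2C=CC(C)(C)Oc2cc1OCOC | intermediate
22 | carbon monoxide | [C-]#[O+] | starting material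
23 | 2-{3-[7-(methoxymethoxy)-2,2-dimethyl-2H-chromen-6-yl]prop-2-ynoyl}-4,6-bis(3-methylbut-2-enyl)benzene-1,3,5-triyl triacetate | CC(=O)Oc1c(C(=O)C#Cc2cc3C=CC(C)(C)Oc3cc2OCOC)c(OC(C)=O)c(CC=C(C)C)c(OC(C)=O)c1CC=C(C)C | intermediate (not isolated)
24 | 3-(diethylamino)-3-[7-(methoxymethoxy)-2,2-dimethyl-2H-chromen-6-yl]-1-[2,4,6-trihydroxy-3,5-bis(3-methylbut-2-enyl)phenyl]prop-2-en-1-one (alkene geometry not defined) | CCN(CC)C(=CC(=O)c1c(O)c(CC=C(C)C)c(O)c(CC=C(C)C)c1O)c1cc2C=CC(C)(C)Oc2cc1OCOC | intermediate (not isolated)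
25 | 5,7-dihydroxy-2-[7-(methoxymethoxy)-2,2-dimethyl-2H-chromen-6-yl]-6,8-bis(3-methylbut-2-enyl)-4H-chromen-4-one | CC(C)=CCc1c(O)c(CC=C(C)C)c2OC(c3cc4C=CC(C)(C)Oc4cc3OCOC)=CC(=O)c2c1O | intermediate
26 | 5,7-bis(methoxymethoxy)-2-[7-(methoxymethoxy)-2,2-dimethyl-2H-chromen-6-yl]-6,8-bis(3-methylbut-2-enyl)-4H-chromen-4-one | CC(C)=CCc1c(OCOC)c(CC=C(C)C)c2OC(c3cc4C=CC(C)(C)Oc4cc3OCOC)=CC(=O)c2c1OCOC | intermediate
27 | (2S)-4-{[diethoxy(methyl)silyl]oxy}-5,7-bis(methoxymethoxy)-2-[7-(methoxymethoxy)-2,2-dimethyl-2H-chromen-6-yl]-6,8-bis(3-methylbut-2-enyl)-2H-chromene | CCO[Si](C)(OCC)OC1=C[C@@H](c2cc3C=CC(C)(C)Oc3cc2OCOC)Oc2c(CC=C(C)C)c(OCOC)c(CC=C(C)C)c(OCOC)c12 | intermediate (not isolated)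
28 | (2S)-5,7-bis(methoxymethoxy)-2-[7-(methoxymethoxy)-2,2-dimethyl-2H-chromen-6-yl]-6,8-bis(3-methylbut-2-enyl)chroman-4-one | CC(C)=CCc1c(OCOC)c(CC=C(C)C)c2c(c1OCOC)C(=O)C[C@@H](c1cc3c(cc1OCOC)OC(C)(C)C=C3)O2 | intermediate
29 | euchrenone a3, (2S)-5,7-dihydroxy-2-(7-hydroxy-2,2-dimethyl-2H-chromen-6-yl)-6,8-bis(3-methylbut-2-enyl)chroman-4-one | CC(C)=CCc1c(O)c(CC=C(C)C)c2c(c1O)C(=O)C[C@@H](c1cc3c(cc1O)OC(C)(C)C=C3)O2 | target

**Step count and risks**

Total: 14 steps. Longest linear sequence: 9 steps (steps 1–5 and 11–14 from phloroglucinol; the resorcinol branch, steps 6–10 and 11–14, is equally long).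

Steps most likely to fail:

1. Step 11. Direct alkynylation may outrun CO insertion, the electron-rich ring may lose iodine once its esters are cleaved, or closure may take the five-membered course. In the fallback C4 is brought in as a formyl carbon and ring C is closed without palladium. Setting out from 7, metalation as in step 4 (aryllithium 8) and a DMF quench should give 2,4,6-tris(methoxymethoxy)-3,5-bis(3-methylbut-2-enyl)benzaldehyde F1. Brief exposure to dilute HCl in MeOH at 0 °C, where the carbonyl-assisted ortho acetal is cleaved first (the two ortho acetals are equivalent, so the symmetry argument still holds), should give 2-hydroxy-4,6-bis(methoxymethoxy)-3,5-bis(3-methylbut-2-enyl)benzaldehyde F2. Addition of the lithium acetylide of 21 (2.2 equiv, THF, −78 °C) should give 1-[2-hydroxy-4,6-bis(methoxymethoxy)-3,5-bis(3-methylbut-2-enyl)phenyl]-3-[7-(methoxymethoxy)-2,2-dimethyl-2H-chromen-6-yl]prop-2-yn-1-ol F3. MnO2 in CH2Cl2 should oxidise it to 1-[2-hydroxy-4,6-bis(methoxymethoxy)-3,5-bis(3-methylbut-2-enyl)phenyl]-3-[7-(methoxymethoxy)-2,2-dimethyl-2H-chromen-6-yl]prop-2-yn-1-one F4. Diethylamine in ethanol then closes ring C by the same amine-mediated 6-endo addition–elimination and gives 26 directly, so step 12 is skipped and the route resumes at step 13.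

2. Step 13. The hindered, electron-rich enone may be reduced sluggishly, the ligand may discriminate the two faces of C2 poorly, or the copper enolate may open ring C by β-aryloxide elimination. The fallback separates reduction from stereocontrol. Setting out from 26, a non-selective 1,4-reduction with L-Selectride (THF, −78 °C) should give racemic 5,7-bis(methoxymethoxy)-2-[7-(methoxymethoxy)-2,2-dimethyl-2H-chromen-6-yl]-6,8-bis(3-methylbut-2-enyl)chroman-4-one F5. Kinetic resolution by Noyori-type asymmetric transfer hydrogenation (Ru–TsDPEN, HCO2H/Et3N, the catalyst antipode that consumes the 2R ketone), which does not touch the prenyl or chromene alkenes, should convert the unwanted enantiomer into (2R,4R)-5,7-bis(methoxymethoxy)-2-[7-(methoxymethoxy)-2,2-dimethyl-2H-chromen-6-yl]-6,8-bis(3-methylbut-2-enyl)chroman-4-ol F6. Chromatographic separation leaves the unreacted 2S ketone, which is 28, and the route resumes at step 14 at the cost of half the material.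

3. Step 14. Acid may erode the configuration at C2 by ionising the O1–C2 bond next to the 2′,4′-dioxygenated ring, close a prenyl group onto a neighbouring phenol, or add methanol across the chromene double bond. The fallback moves the only acidic deprotection to the achiral flavone, where the B-ring oxygens are conjugated to the electron-poor pyranone, and ends with fluoride. Setting out from 25, HCl in MeOH should remove the single MOM group and give 5,7-dihydroxy-2-(7-hydroxy-2,2-dimethyl-2H-chromen-6-yl)-6,8-bis(3-methylbut-2-enyl)-4H-chromen-4-one F7. TESOTf and 2,6-lutidine in CH2Cl2 should give 5,7-bis(triethylsilyloxy)-2-[2,2-dimethyl-7-(triethylsilyloxy)-2H-chromen-6-yl]-6,8-bis(3-methylbut-2-enyl)-4H-chromen-4-one F8. The copper hydride reduction of step 13 should give (2S)-4-{[diethoxy(methyl)silyl]oxy}-5,7-bis(triethylsilyloxy)-2-[2,2-dimethyl-7-(triethylsilyloxy)-2H-chromen-6-yl]-6,8-bis(3-methylbut-2-enyl)-2H-chromene F9. The crude F9 is treated with HF·pyridine in THF/pyridine at 0 °C, which cleaves the enol silyl ether and the three aryl silyl ethers together under non-basic, weakly acidic conditions and arrives at 29.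

Further compounds
F1 | step 11 | 2,4,6-tris(methoxymethoxy)-3,5-bis(3-methylbut-2-enyl)benzaldehyde | O=Cc1c(OCOC)c(CC=C(C)C)c(OCOC)c(CC=C(C)C)c1OCOC
F2 | step 11 | 2-hydroxy-4,6-bis(methoxymethoxy)-3,5-bis(3-methylbut-2-enyl)benzaldehyde | O=Cc1c(O)c(CC=C(C)C)c(OCOC)c(CC=C(C)C)c1OCOC
F3 | step 11 | (±)-1-[2-hydroxy-4,6-bis(methoxymethoxy)-3,5-bis(3-methylbut-2-enyl)phenyl]-3-[7-(methoxymethoxy)-2,2-dimethyl-2H-chromen-6-yl]prop-2-yn-1-ol | OC(C#Cc1cc2C=CC(C)(C)Oc2cc1OCOC)c1c(O)c(CC=C(C)C)c(OCOC)c(CC=C(C)C)c1OCOC
F4 | step 11 | 1-[2-hydroxy-4,6-bis(methoxymethoxy)-3,5-bis(3-methylbut-2-enyl)phenyl]-3-[7-(methoxymethoxy)-2,2-dimethyl-2H-chromen-6-yl]prop-2-yn-1-one | O=C(C#Cc1cc2C=CC(C)(C)Oc2cc1OCOC)c1c(O)c(CC=C(C)C)c(OCOC)c(CC=C(C)C)c1OCOC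
F5 | step 13 | (±)-5,7-bis(methoxymethoxy)-2-[7-(methoxymethoxy)-2,2-dimethyl-2H-chromen-6-yl]-6,8-bis(3-methylbut-2-enyl)chroman-4-one | CC(C)=CCc1c(OCOC)c(CC=C(C)C)c2c(c1OCOC)C(=O)CC(c1cc3c(cc1OCOC)OC(C)(C)C=C3)O2
F6 | step 13 | (2R,4R)-5,7-bis(methoxymethoxy)-2-[7-(methoxymethoxy)-2,2-dimethyl-2H-chromen-6-yl]-6,8-bis(3-methylbut-2-enyl)chroman-4-ol | CC(C)=CCc1c(OCOC)c(CC=C(C)C)c2c(c1OCOC)[C@H](O)C[C@H](c1cc3c(cc1OCOC)OC(C)(C)C=C3)O2
F7 | step 14 | 5,7-dihydroxy-2-(7-hydroxy-2,2-dimethyl-2H-chromen-6-yl)-6,8-bis(3-methylbut-2-enyl)-4H-chromen-4-one | CC(C)=CCc1c(O)c(CC=C(C)C)c2OC(c3cc4C=CC(C)(C)Oc4cc3O)=CC(=O)c2c1O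
F8 | step 14 | 5,7-bis(triethylsilyloxy)-2-[2,2-dimethyl-7-(triethylsilyloxy)-2H-chromen-6-yl]-6,8-bis(3-methylbut-2-enyl)-4H-chromen-4-one | CC(C)=CCc1c(O[Si](CC)(CC)CC)c(CC=C(C)C)c2OC(c3cc4C=CC(C)(C)Oc4cc3O[Si](CC)(CC)CC)=CC(=O)c2c1O[Si](CC)(CC)CC
F9 | step 14 | (2S)-4-{[diethoxy(methyl)silyl]oxy}-5,7-bis(triethylsilyloxy)-2-[2,2-dimethyl-7-(triethylsilyloxy)-2H-chromen-6-yl]-6,8-bis(3-methylbut-2-enyl)-2H-chromene | CCO[Si](C)(OCC)OC1=C[C@@H](c2cc3C=CC(C)(C)Oc3cc2O[Si](CC)(CC)CC)Oc2c(CC=C(C)C)c(O[Si](CC)(CC)CC)c(CC=C(C)C)c(O[Si](CC)(CC)CC)c12
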